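**Retrosynthetic overview** (xanthane numbering: half A = C1–C15, carrying the free α-methylene lactone and C1–OH; half B = primed atoms, the spiro-lactone half; ring C = C1–C2–C3–C11′–C13′–C5)

1. Ring C is closed last at C2=C3 by intramolecular aldol condensation of a C1 α-hydroxy aldehyde (C2) with the C3 methylene of an acetonyl group on C11′; the acetonyl group is a Wacker-oxidised allyl group (C3–C4–C15).
2. The spiro centre C11′ is set by decarboxylative allyl transfer onto the convex face of the cis-fused lactone B; that lactone is closed by the key C11′–C7′ bond, a 5-exo 1,8-Michael addition of a malonate carbon tethered through O8′.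
3. Enabling feature: with the ring-B unsaturation placed at C6′=C7′, C7′ is the ζ-terminus of the through-conjugated trienone C7′=C6′–C5′=C1′–C2′=C3′–C4′=O. O8′ on the neighbouring ring carbon holds C11′ five atoms away, and C11′ is α to the lactone carbonyl C12′, so a second, temporary carboxylate makes it a soft malonate carbon.
4. The two halves are mirror images at C7/C8/C10 versus C7′/C8′/C10′, so each comes from its own enantiomer of 5-(hydroxymethyl)butanolide via the cyclohept-3-enones 8 and 20 (lactone α-methylation, Weinreb ketone, ring-closing metathesis). Half A gets lactone A by a 5-exo vinyl-radical closure and is joined at C5–C13′ by Mannich/Michael chemistry; C2 is added to the C1 ketone.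
5. Order of ring formation: cycloheptene B and cycloheptene A (metathesis), lactone A (radical), spiro-lactone B (key step), ring C (aldol condensation).

Key step: step 22

Remarks on the chemistry
- In the given structure C7, C8, C10 of half A are (R,R,S) and C7′, C8′, C10′ of half B are (S,S,R); the halves are therefore built from enantiomeric series. Both enantiomers of 5-(hydroxymethyl)oxolan-2-one (from L- and D-glutamic acid) are assumed to be commercial.
- Centres written without configuration (acetal carbon C12 in 22–29, C5 in 24 and 25, the malonate carbon in 27–31) are epimer mixtures that converge later.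

**Route**

Step 1
Reactants: 1 (S)-5-(hydroxymethyl)oxolan-2-one
Product: 3 (S)-5-ethenyloxolan-2-one, via aldehyde 2 (not isolated)
Conditions: Dess–Martin periodinane, CH2Cl2, 0 to 20 °C; filter, concentrate; Ph3P=CH2 (from Ph3PCH3Br, KN(SiMe3)2), THF, −78 to 0 °C
Reagents that add atoms: methyltriphenylphosphonium bromide (as its ylide), C[P+](c1ccccc1)(c1ccccc1)c1ccccc1.[Br-]
Why: Dess–Martin oxidation gives the labile α-oxy aldehyde, which is methylenated at once by a low-temperature Wittig reaction so that the purchased C8′ stereocentre is carried over unchanged.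

Step 2
Reactants: 3 (S)-5-ethenyloxolan-2-one
Product: 4 (3R,5S)-5-ethenyl-3-methyloxolan-2-one
Conditions: LiN(i-Pr)2, THF, −78 °C; MeI, −78 to −40 °C
Reagents that add atoms: iodomethane, CI
Why: Enolate alkylation of a γ-substituted butanolide occurs anti to the C5 vinyl group, giving the trans methyl centre (C10′) by 1,3-induction.

Step 3
Reactants: 4 (3R,5S)-5-ethenyl-3-methyloxolan-2-one
Product: 6 (2R,4S)-4-[(tert-butyldimethylsilyl)oxy]-N-methoxy-N,2-dimethylhex-5-enamide, via hydroxy amide 5 (not isolated)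
Conditions: MeNH(OMe)·HCl, i-PrMgCl, THF, −20 to 0 °C; aqueous work-up; crude: TBSCl, imidazole, DMF, 20 °C
Reagents that add atoms: N,O-dimethylhydroxylamine hydrochloride, CNOC.Cl; tert-butyl(chloro)dimethylsilane, CC(C)(C)[Si](C)(C)Cl
Why: Weinreb aminolysis with the chloromagnesium amide opens the lactone without touching either stereocentre, and immediate silylation prevents relactonisation.

Step 4
Reactants: 6 (2R,4S)-4-[(tert-butyldimethylsilyl)oxy]-N-methoxy-N,2-dimethylhex-5-enamide
Product: 7 (5R,7S)-7-[(tert-butyldimethylsilyl)oxy]-5-methylnona-1,8-dien-4-one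
Conditions: allylMgBr, THF, −78 to −20 °C; cold aqueous NH4Cl
Reagents that add atoms: allylmagnesium bromide, C=CC[Mg]Br
Why: Grignard addition to the Weinreb amide stops at the ketone through the chelated tetrahedral intermediate, and the cold neutral quench keeps the β,γ-alkene out of conjugation and C5 unepimerised.

Step 5
Reactants: 7 (5R,7S)-7-[(tert-butyldimethylsilyl)oxy]-5-methylnona-1,8-dien-4-one
Product: 8 (5S,7R)-5-[(tert-butyldimethylsilyl)oxy]-7-methylcyclohept-3-en-1-one
Conditions: second-generation Grubbs catalyst (H2IMes)(PCy3)Cl2Ru=CHPh (3 mol%), 1,4-benzoquinone (10 mol%), CH2Cl2, 0.005 M, 40 °C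
Reagents that add atoms: none
Why: Ring-closing metathesis of the two terminal alkenes closes the seven-membered ring with loss of ethene, and benzoquinone suppresses hydride-induced alkene migration.

Step 6
Reactants: 8 (5S,7R)-5-[(tert-butyldimethylsilyl)oxy]-7-methylcyclohept-3-en-1-one
Product: 9 (5S,7R)-5-[(tert-butyldimethylsilyl)oxy]-7-methylcyclohepta-1,3-dien-1-yl trifluoromethanesulfonate
Conditions: KN(SiMe3)2, THF, −78 °C; PhNTf2, −78 to 0 °C
Reagents that add atoms: N-phenylbis(trifluoromethanesulfonimide), O=S(=O)(N(c1ccccc1)S(=O)(=O)C(F)(F)F)C(F)(F)F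
Why: Deprotonation occurs at the doubly activated C2 methylene (α to C=O and allylic) rather than at the methyl-bearing carbon, and O-triflation of the dienolate gives the cross-coupling handle (enol triflate formation).

Step 7
Reactants: 9 (5S,7R)-5-[(tert-butyldimethylsilyl)oxy]-7-methylcyclohepta-1,3-dien-1-yl trifluoromethanesulfonate
Product: 10 tert-butyldimethyl{[(1S,6R)-6-methyl-5-[(E)-2-(2-methyl-1,3-dioxolan-2-yl)ethenyl]cyclohepta-2,4-dien-1-yl]oxy}silane
Conditions: 2-methyl-2-vinyl-1,3-dioxolane, Pd(OAc)2 (5 mol%), PPh3 (10 mol%), Et3N, DMF, 60 °C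
Reagents that add atoms: 2-methyl-2-vinyl-1,3-dioxolane, C=CC1(C)OCCO1
Why: The Heck reaction of the dienyl triflate gives the (E)-triene by syn insertion and syn β-hydride elimination, and the ketal keeps the future Michael acceptor silent until step 21.

Step 8
Reactants: 10 silyl ether of the triene ketal
Product: 11 (1S,6R)-6-methyl-5-[(E)-2-(2-methyl-1,3-dioxolan-2-yl)ethenyl]cyclohepta-2,4-dien-1-ol
Conditions: Bu4NF, THF, 0 to 20 °C
Reagents that add atoms: none
Why: Fluoride cleaves the silyl ether, and the triene ketal has no base-sensitive site.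

Step 9
Reactants: 11 (1S,6R)-6-methyl-5-[(E)-2-(2-methyl-1,3-dioxolan-2-yl)ethenyl]cyclohepta-2,4-dien-1-ol
Product: 12 (1S,6R)-6-methyl-5-[(E)-2-(2-methyl-1,3-dioxolan-2-yl)ethenyl]cyclohepta-2,4-dien-1-yl prop-2-en-1-yl propanedioate
Conditions: allyl hydrogen malonate, DCC, DMAP (10 mol%), CH2Cl2, 0 to 20 °C
Reagents that add atoms: 3-oxo-3-(prop-2-en-1-yloxy)propanoic acid, C=CCOC(=O)CC(=O)O
Why: Steglich esterification attaches the doubly activated carbon (future C11′) through O8′ and brings in the allyl carboxylate that later leaves as CO2.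

Step 10
Reactants: 13 (R)-5-(hydroxymethyl)oxolan-2-one
Product: 15 (R)-5-ethenyloxolan-2-one, via aldehyde 14 (not isolated)
Conditions: Dess–Martin periodinane, CH2Cl2, 0 to 20 °C; filter, concentrate; Ph3P=CH2 (from Ph3PCH3Br, KN(SiMe3)2), THF, −78 to 0 °C
Reagents that add atoms: methyltriphenylphosphonium bromide (as its ylide), C[P+](c1ccccc1)(c1ccccc1)c1ccccc1.[Br-]
Why: Same Dess–Martin oxidation and Wittig methylenation as step 1, here carrying the purchased C8 stereocentre of half A.

Step 11
Reactants: 15 (R)-5-ethenyloxolan-2-one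
Product: 16 (3S,5R)-5-ethenyl-3-methyloxolan-2-one
Conditions: LiN(i-Pr)2, THF, −78 °C; MeI, −78 to −40 °C
Reagents that add atoms: iodomethane, CI
Why: Enolate alkylation anti to the C5 vinyl group sets the trans methyl centre (C10), as in step 2.

Step 12
Reactants: 16 (3S,5R)-5-ethenyl-3-methyloxolan-2-one
Product: 18 (2S,4R)-4-[(tert-butyldimethylsilyl)oxy]-N-methoxy-N,2-dimethylhex-5-enamide, via hydroxy amide 17 (not isolated)
Conditions: MeNH(OMe)·HCl, i-PrMgCl, THF, −20 to 0 °C; aqueous work-up; crude: TBSCl, imidazole, DMF, 20 °C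
Reagents that add atoms: N,O-dimethylhydroxylamine hydrochloride, CNOC.Cl; tert-butyl(chloro)dimethylsilane, CC(C)(C)[Si](C)(C)Cl
Why: Weinreb aminolysis and immediate silylation, as in step 3.

Step 13
Reactants: 18 (2S,4R)-4-[(tert-butyldimethylsilyl)oxy]-N-methoxy-N,2-dimethylhex-5-enamide
Product: 19 (5S,7R)-7-[(tert-butyldimethylsilyl)oxy]-5-methylnona-1,8-dien-4-one
Conditions: allylMgBr, THF, −78 to −20 °C; cold aqueous NH4Cl
Reagents that add atoms: allylmagnesium bromide, C=CC[Mg]Br
Why: Weinreb ketone synthesis, as in step 4.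

Step 14
Reactants: 19 (5S,7R)-7-[(tert-butyldimethylsilyl)oxy]-5-methylnona-1,8-dien-4-one
Product: 20 (5R,7S)-5-[(tert-butyldimethylsilyl)oxy]-7-methylcyclohept-3-en-1-one
Conditions: second-generation Grubbs catalyst (H2IMes)(PCy3)Cl2Ru=CHPh (3 mol%), 1,4-benzoquinone (10 mol%), CH2Cl2, 0.005 M, 40 °C
Reagents that add atoms: none
Why: Ring-closing metathesis, as in step 5.

Step 15
Reactants: 20 (5R,7S)-5-[(tert-butyldimethylsilyl)oxy]-7-methylcyclohept-3-en-1-one
Product: 21 (5R,7S)-5-hydroxy-7-methylcyclohept-3-en-1-one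
Conditions: HF·pyridine, pyridine–THF, 0 to 20 °C
Reagents that add atoms: none
Why: Acidic fluoride removes the silyl group without base that would move the β,γ-alkene into conjugation or epimerise C7.

Step 16
Reactants: 21 (5R,7S)-5-hydroxy-7-methylcyclohept-3-en-1-one
Product: 22 (5R,7S)-5-[(2-bromo-1-methoxyprop-2-en-1-yl)oxy]-7-methylcyclohept-3-en-1-one
Conditions: methoxyallene, N-bromosuccinimide, CH2Cl2, −78 to −20 °C
Reagents that add atoms: 1-methoxypropa-1,2-diene, COC=C=C; N-bromosuccinimide, O=C1CCC(=O)N1Br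
Why: Bromonium attack on the central carbon of the electron-rich allene and capture of the oxocarbenium ion by the alcohol give the 2-bromoallyl mixed acetal (haloacetalisation of the Ueno–Stork type).

Step 17
Reactants: 22 bromoallyl acetal
Product: 23 (3aR,7S,8aR)-2-methoxy-7-methyl-3-methylideneoctahydro-6H-cyclohepta[b]furan-6-one
Conditions: Bu3SnH (syringe pump), AIBN (10 mol%), PhH, 0.01 M, 80 °C
Reagents that add atoms: none
Why: The vinyl radical cyclises 5-exo-trig onto C7 on the face of the C8–O tether, so lactone A (as its α-methylene acetal) is closed cis-fused and C7 is set by C8 before the C6 radical is reduced by the stannane.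

Step 18
Reactants: 23 keto acetal
Product: 24 5-[(dimethylamino)methyl] derivative of 23
Conditions: LiN(i-Pr)2, THF, −78 °C; CH2=NMe2+ I−, −78 to 0 °C
Reagents that add atoms: N,N-dimethylmethyleneiminium iodide, C=[N+](C)C.[I-]
Why: Kinetic enolisation takes place at the less substituted C5 methylene and the enolate is aminomethylated (Mannich reaction), leaving C10 untouched.

Step 19
Reactants: 24 Mannich base; 12 allyl dienyl malonate
Product: 27 Michael adduct of halves A and B (C5 side chain β), via ammonium iodide 25 (not isolated), via enone 26 (not isolated)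
Conditions: MeI, Et2O, 20 °C; evaporate; 12, DBU, MeCN, 0 to 20 °C
Reagents that add atoms: none
Why: Quaternisation and E1cB elimination unveil the exo-methylene ketone, the soft malonate adds to it (Michael addition, forming C13′–C11′), and the enolate is protonated at C5 from the open α-face, opposite the C10 methyl and the acetal ring, which places the side chain β and also gives the more stable 2,7-cis ketone.

Step 20
Reactants: 27 Michael adduct
Product: 28 tertiary alcohol (C1: β-OH, α-CH2OPMB)
Conditions: LiN(SiMe3)2 (1.05 equiv), THF, −78 °C; then PMBOCH2Li (from Bu3SnCH2OPMB, n-BuLi), CeCl3, THF, −78 °C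
Reagents that add atoms: tributyl{[(4-methoxyphenyl)methoxy]methyl}stannane (as its lithio derivative), CCCC[Sn](CCCC)(CCCC)COCc1ccc(OC)cc1
Why: With the malonate masked as its lithium enolate, the organocerium reagent adds to the only free carbonyl (1,2-addition) from the α-face, anti to the two flanking β substituents (C10–Me and the C5 side chain), which gives the β tertiary alcohol and brings in C2.

Step 21
Reactants: 28 tertiary alcohol
Product: 30 trienone with α-methylene lactone A, via lactol 29 (not isolated)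
Conditions: 1 M HCl–THF (1:4), 20 °C; extract; TEMPO (10 mol%), PhI(OAc)2, CH2Cl2, 20 °C
Reagents that add atoms: water, O
Why: Aqueous acid hydrolyses the dioxolane and the methyl acetal, and the oxoammonium cycle (TEMPO, PhI(OAc)2) oxidises only the allylic lactol to the lactone, leaving the tertiary alcohol and the PMB ether alone.

Step 22
Reactants: 30 trienone malonate
Product: 32 allyl spiro-lactone (C11′: allyl convex, C13′ concave), via lactone malonate 31 (not isolated)
Conditions: Cs2CO3 (0.2 equiv), THF–MeCN (4:1), 0.01 M, 0 to 20 °C; then Pd(PPh3)4 (5 mol%), 40 to 60 °C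
Reagents that add atoms: none
Why: Proposed new method: catalytic carbonate deprotonates the malonate carbon C11′, the most acidic C–H by several pK units, which adds 5-exo-trig to C7′, the ζ-terminus of the trienone (a 1,8-Michael addition; the closest known reactions are intramolecular Michael and vinylogous 1,6-Michael additions of malonates and 1,8-additions of soft nucleophiles to tropones), and the extended enolate is reprotonated at C6′ to give the conjugated dienone. The O8′ tether allows bond formation only on its own face, so the γ-lactone closes cis-fused and C7′ is set by C8′. The malonate centre made in this closure is deliberately temporary: zerovalent palladium then ionises the allyl ester, CO2 is lost, and the lactone enolate recombines with the π-allyl fragment (decarboxylative Tsuji allylation). The allyl group enters on the convex face of the cis-fused bicyclic lactone, anti to the cycloheptene ring, which fixes the spiro centre C11′ with C13′ on the concave face. The step needs attack at C7′ rather than C5′ or C2′, secured because only C7′ gives a five-membered ring, and C-allylation rather than protonation or O-allylation of the enolate, favoured by ion-pair recombination in THF.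

Step 23
Reactants: 32 allyl spiro-lactone
Product: 33 methyl ketone (allyl converted to CH2C(O)CH3)
Conditions: PdCl2 (10 mol%), CuCl (0.5 equiv, co-catalyst), O2 (1 atm), DMF–H2O (7:1), 20 °C
Reagents that add atoms: water, O
Why: Tsuji–Wacker oxidation converts the monosubstituted terminal alkene into the methyl ketone by Markovnikov hydroxypalladation, while the 1,1-disubstituted and conjugated alkenes react much more slowly.

Step 24
Reactants: 33 methyl ketone
Product: 34 diol (C1–OH and C2–OH)
Conditions: DDQ, CH2Cl2–pH 7 buffer (10:1), 0 °C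
Reagents that add atoms: none
Why: DDQ oxidises the electron-rich PMB ether to an oxocarbenium ion that is hydrolysed to the primary alcohol (oxidative PMB cleavage).

Step 25
Reactants: 34 diol
Product: 36 target compound, via aldehyde 35 (not isolated)
Conditions: TEMPO (10 mol%), PhI(OAc)2, CH2Cl2, 20 °C; then DBU (1.2 equiv), 0 to 20 °C
Reagents that add atoms: none
Why: The oxoammonium oxidation touches only the primary hydroxyl, and the α-hydroxy aldehyde then undergoes intramolecular aldol condensation (6-enolexo-exo-trig; only the C3 methylene can reach C2 in a six-membered ring) with E1cB dehydration to the C2=C3 enone of ring C, creating no new stereocentre.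

**Compound list**

1 | (S)-5-(hydroxymethyl)oxolan-2-one | OC[C@@H]1CCC(=O)O1 | starting material
2 | (S)-5-oxooxolane-2-carbaldehyde | O=C[C@@H]1CCC(=O)O1 | intermediate
3 | (S)-5-ethenyloxolan-2-one | C=C[C@@H]1CCC(=O)O1 | intermediate
4 | (3R,5S)-5-ethenyl-3-methyloxolan-2-one | C=C[C@@H]1C[C@@H](C)C(=O)O1 | intermediate
5 | (2R,4S)-4-hydroxy-N-methoxy-N,2-dimethylhex-5-enamide | O[C@H](C=C)C[C@@H](C)C(=O)N(C)OC | intermediate
6 | (2R,4S)-4-[(tert-butyldimethylsilyl)oxy]-N-methoxy-N,2-dimethylhex-5-enamide | CC(C)(C)[Si](C)(C)O[C@H](C=C)C[C@@H](C)C(=O)N(C)OC | intermediate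
7 | (5R,7S)-7-[(tert-butyldimethylsilyl)oxy]-5-methylnona-1,8-dien-4-one | CC(C)(C)[Si](C)(C)O[C@H](C=C)C[C@@H](C)C(=O)CC=C | intermediate
8 | (5S,7R)-5-[(tert-butyldimethylsilyl)oxy]-7-methylcyclohept-3-en-1-one | CC(C)(C)[Si](C)(C)O[C@H]1C[C@@H](C)C(=O)CC=C1 | intermediate
9 | (5S,7R)-5-[(tert-butyldimethylsilyl)oxy]-7-methylcyclohepta-1,3-dien-1-yl trifluoromethanesulfonate | CC(C)(C)[Si](C)(C)O[C@H]1C[C@@H](C)C(OS(=O)(=O)C(F)(F)F)=CC=C1 | intermediate
10 | tert-butyldimethyl{[(1S,6R)-6-methyl-5-[(E)-2-(2-methyl-1,3-dioxolan-2-yl)ethenyl]cyclohepta-2,4-dien-1-yl]oxy}silane | CC(C)(C)[Si](C)(C)O[C@H]1C[C@@H](C)C(/C=C/C2(C)OCCO2)=CC=C1 | intermediate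
11 | (1S,6R)-6-methyl-5-[(E)-2-(2-methyl-1,3-dioxolan-2-yl)ethenyl]cyclohepta-2,4-dien-1-ol | O[C@H]1C[C@@H](C)C(/C=C/C2(C)OCCO2)=CC=C1 | intermediate
12 | (1S,6R)-6-methyl-5-[(E)-2-(2-methyl-1,3-dioxolan-2-yl)ethenyl]cyclohepta-2,4-dien-1-yl prop-2-en-1-yl propanedioate | C=CCOC(=O)CC(=O)O[C@H]1C[C@@H](C)C(/C=C/C2(C)OCCO2)=CC=C1 | intermediate
13 | (R)-5-(hydroxymethyl)oxolan-2-one | OC[C@H]1CCC(=O)O1 | starting material
14 | (R)-5-oxooxolane-2-carbaldehyde | O=C[C@H]1CCC(=O)O1 | intermediate
15 | (R)-5-ethenyloxolan-2-one | C=C[C@H]1CCC(=O)O1 | intermediate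
16 | (3S,5R)-5-ethenyl-3-methyloxolan-2-one | C=C[C@H]1C[C@H](C)C(=O)O1 | intermediate
17 | (2S,4R)-4-hydroxy-N-methoxy-N,2-dimethylhex-5-enamide | O[C@@H](C=C)C[C@H](C)C(=O)N(C)OC | intermediate
18 | (2S,4R)-4-[(tert-butyldimethylsilyl)oxy]-N-methoxy-N,2-dimethylhex-5-enamide | CC(C)(C)[Si](C)(C)O[C@@H](C=C)C[C@H](C)C(=O)N(C)OC | intermediate
19 | (5S,7R)-7-[(tert-butyldimethylsilyl)oxy]-5-methylnona-1,8-dien-4-one | CC(C)(C)[Si](C)(C)O[C@@H](C=C)C[C@H](C)C(=O)CC=C | intermediate
20 | (5R,7S)-5-[(tert-butyldimethylsilyl)oxy]-7-methylcyclohept-3-en-1-one | CC(C)(C)[Si](C)(C)O[C@@H]1C[C@H](C)C(=O)CC=C1 | intermediate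
21 | (5R,7S)-5-hydroxy-7-methylcyclohept-3-en-1-one | O[C@@H]1C[C@H](C)C(=O)CC=C1 | intermediate
22 | (5R,7S)-5-[(2-bromo-1-methoxyprop-2-en-1-yl)oxy]-7-methylcyclohept-3-en-1-one (acetal epimers) | COC(O[C@@H]1C[C@H](C)C(=O)CC=C1)C(Br)=C | intermediate
23 | (3aR,7S,8aR)-2-methoxy-7-methyl-3-methylideneoctahydro-6H-cyclohepta[b]furan-6-one (C2 epimers; cis-fused) | COC1O[C@@H]2C[C@H](C)C(=O)CC[C@@H]2C1=C | intermediate
24 | 5-[(dimethylamino)methyl] derivative of 23 (C5 epimers) | COC1O[C@@H]2C[C@H](C)C(=O)C(CN(C)C)C[C@@H]2C1=C | intermediate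
25 | trimethylammonium iodide of 24 | COC1O[C@@H]2C[C@H](C)C(=O)C(C[N+](C)(C)C)C[C@@H]2C1=C.[I-] | intermediate
26 | 5-methylidene derivative of 23 (exo-methylene ketone) | COC1O[C@@H]2C[C@H](C)C(=O)C(=C)C[C@@H]2C1=C | intermediate
27 | Michael adduct: keto acetal 23 carrying at C5 (β, cis to C10–Me; C5–H α) the chain CH2–CH(CO2allyl)–CO2R, R = dienyl of 11 (malonate CH epimers) | COC1O[C@@H]2C[C@H](C)C(=O)[C@H](CC(C(=O)OCC=C)C(=O)O[C@H]3C[C@@H](C)C(/C=C/C4(C)OCCO4)=CC=C3)C[C@@H]2C1=C | intermediate
28 | tertiary alcohol: 27 with C1 converted into C(β-OH)(α-CH2O-4-methoxybenzyl) | COC1O[C@@H]2C[C@H](C)[C@@](O)(COCc3ccc(OC)cc3)[C@H](CC(C(=O)OCC=C)C(=O)O[C@H]3C[C@@H](C)C(/C=C/C4(C)OCCO4)=CC=C3)C[C@@H]2C1=C | intermediate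
29 | lactol trienone: 28 with the dioxolane hydrolysed to the methyl ketone and the methyl acetal to the lactol | OC1O[C@@H]2C[C@H](C)[C@@](O)(COCc3ccc(OC)cc3)[C@H](CC(C(=O)OCC=C)C(=O)O[C@H]3C[C@@H](C)C(/C=C/C(C)=O)=CC=C3)C[C@@H]2C1=C | intermediate
30 | trienone malonate with α-methylene lactone A (lactol of 29 oxidised) | C=C1C(=O)O[C@@H]2C[C@H](C)[C@@](O)(COCc3ccc(OC)cc3)[C@H](CC(C(=O)OCC=C)C(=O)O[C@H]3C[C@@H](C)C(/C=C/C(C)=O)=CC=C3)C[C@H]12 | intermediate
31 | lactone malonate: cis-fused lactone B closed (C7′–C11′), C11′ bearing CO2allyl and C13′H2–half A (C11′ epimers), conjugated dienone in half B | C=C1C(=O)O[C@@H]2C[C@H](C)[C@@](O)(COCc3ccc(OC)cc3)[C@H](CC3(C(=O)OCC=C)C(=O)O[C@H]4C[C@@H](C)C(/C=C/C(C)=O)=CC[C@@H]34)C[C@H]12 | intermediate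
32 | allyl spiro-lactone: C11′ bearing allyl (convex face, cis to H-7′) and C13′H2–half A (concave face) | C=C1C(=O)O[C@@H]2C[C@H](C)[C@@](O)(COCc3ccc(OC)cc3)[C@H](C[C@@]3(CC=C)C(=O)O[C@H]4C[C@@H](C)C(/C=C/C(C)=O)=CC[C@@H]34)C[C@H]12 | intermediate
33 | methyl ketone: 32 with the allyl group oxidised to CH2C(O)CH3 (C3–C4–C15) | C=C1C(=O)O[C@@H]2C[C@H](C)[C@@](O)(COCc3ccc(OC)cc3)[C@H](C[C@@]3(CC(C)=O)C(=O)O[C@H]4C[C@@H](C)C(/C=C/C(C)=O)=CC[C@@H]34)C[C@H]12 | intermediate
34 | diol: 33 without the 4-methoxybenzyl group (C1–OH, C2–OH) | C=C1C(=O)O[C@@H]2C[C@H](C)[C@@](O)(CO)[C@H](C[C@@]3(CC(C)=O)C(=O)O[C@H]4C[C@@H](C)C(/C=C/C(C)=O)=CC[C@@H]34)C[C@H]12 | intermediate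
35 | α-hydroxy aldehyde: 34 with C2 oxidised to CHO | C=C1C(=O)O[C@@H]2C[C@H](C)[C@@](O)(C=O)[C@H](C[C@@]3(CC(C)=O)C(=O)O[C@H]4C[C@@H](C)C(/C=C/C(C)=O)=CC[C@@H]34)C[C@H]12 | intermediate
36 | target compound (CNP0168949.2) | C=C1C(=O)O[C@@H]2C[C@H](C)[C@@]3(O)C=C(C(C)=O)[C@]4(C[C@@H]3C[C@H]12)C(=O)O[C@H]1C[C@@H](C)C(/C=C/C(C)=O)=CC[C@H]14 | target

**Summary**

Total step count: 25. Longest linear sequence: 16 steps (steps 10–18, then 19–25; the branch 1–9 plus 19–25 is equally long).

Steps most likely to fail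

1. Step 22 (proposed new method). The carbanion may fail to reach C7′ (ester rotamer, hindered tertiary malonate) or may be consumed by acyl transfer to the C1 hydroxyl, and the palladium stage may end in protonation instead of allylation of the enolate. Fallback with known chemistry, setting out from 30 and returning at 31: the malonate is brominated (NaH, THF, −78 °C; N-bromosuccinimide) to the bromomalonate F1. The lactone is then closed by a tin-hydride-mediated 5-exo radical cyclisation of the malonyl radical onto C7′ (Bu3SnH, Et3B/air, PhH, high dilution), followed by brief DBU treatment to bring the diene into conjugation with the ketone. This gives 31, isolated, which is carried on by the palladium-catalysed decarboxylative allylation to 32.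

2. Step 20. The hindered α,α′-disubstituted ketone may be enolised instead of attacked, which would also epimerise C5 and C10, and facial selectivity at C1 may be incomplete. Fallback, setting out from 27 and returning at 28: the less basic silylmethyl Grignard reagent (i-PrO)Me2SiCH2MgCl with CeCl3 adds to the ketone to give the silane F2. Tamao oxidation (KF, KHCO3, H2O2, THF–MeOH) gives the diol F3, and the primary hydroxyl is etherified selectively through its stannylene acetal (Bu2SnO; 4-methoxybenzyl chloride, CsF) to give 28.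

3. Step 25. The free tertiary α-hydroxy aldehyde may undergo α-ketol rearrangement or hemiketal formation with the C4 ketone before the aldol closure, or the aldol may stop before dehydration. Fallback, setting out from 33 and returning at 36: the tertiary hydroxyl is masked first (N-trimethylsilylimidazole, 60 °C) to give the silyl ether F4, and DDQ cleavage gives the primary alcohol F5. Oxidation (TEMPO, PhI(OAc)2) and DBU-mediated condensation then give the silyl-protected enone F6, and HF·pyridine releases 36.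

Further compounds
F1 | step 22 | bromomalonate of 30 (Br on the malonate carbon) | C=C1C(=O)O[C@@H]2C[C@H](C)[C@@](O)(COCc3ccc(OC)cc3)[C@H](CC(Br)(C(=O)OCC=C)C(=O)O[C@H]3C[C@@H](C)C(/C=C/C(C)=O)=CC=C3)C[C@H]12
F2 | step 20 | silane: 27 with C1 converted into C(β-OH)(α-CH2SiMe2O-i-Pr) | COC1O[C@@H]2C[C@H](C)[C@@](O)(C[Si](C)(C)OC(C)C)[C@H](CC(C(=O)OCC=C)C(=O)O[C@H]3C[C@@H](C)C(/C=C/C4(C)OCCO4)=CC=C3)C[C@@H]2C1=C
F3 | step 20 | diol: 27 with C1 converted into C(β-OH)(α-CH2OH) | COC1O[C@@H]2C[C@H](C)[C@@](O)(CO)[C@H](CC(C(=O)OCC=C)C(=O)O[C@H]3C[C@@H](C)C(/C=C/C4(C)OCCO4)=CC=C3)C[C@@H]2C1=C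
F4 | step 25 | trimethylsilyl ether of 33 at the C1 hydroxyl | C=C1C(=O)O[C@@H]2C[C@H](C)[C@@](O[Si](C)(C)C)(COCc3ccc(OC)cc3)[C@H](C[C@@]3(CC(C)=O)C(=O)O[C@H]4C[C@@H](C)C(/C=C/C(C)=O)=CC[C@@H]34)C[C@H]12
F5 | step 25 | primary alcohol: F4 without the 4-methoxybenzyl group | C=C1C(=O)O[C@@H]2C[C@H](C)[C@@](O[Si](C)(C)C)(CO)[C@H](C[C@@]3(CC(C)=O)C(=O)O[C@H]4C[C@@H](C)C(/C=C/C(C)=O)=CC[C@@H]34)C[C@H]12
F6 | step 25 | C1 trimethylsilyl ether of the target | C=C1C(=O)O[C@@H]2C[C@H](C)[C@@]3(O[Si](C)(C)C)C=C(C(C)=O)[C@]4(C[C@@H]3C[C@H]12)C(=O)O[C@H]1C[C@@H](C)C(/C=C/C(C)=O)=CC[C@H]14
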